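**Retrosynthetic overview**

- The target is the O-acetate of the corresponding primary alcohol; that alcohol comes from an N1-(2,4-dimethoxybenzyl), O-silyl imidazole by acidolysis.
- The side chain is joined at C2 (the only ring carbon between two nitrogens) by C2-lithiation of the N1-protected 4,5-disubstituted imidazole and alkylation with tert-butyl(4-iodobutoxy)dimethylsilane.
- The imidazole ring (N1–C2–N3–C4–C5) is the only ring formed. The strategy rests on its single C–C bond, C4–C5, which joins the methyl-bearing carbon to the arylethyl-bearing carbon. A van Leusen closure makes C4–C5 and N1–C2: the aldimine gives C5 and N1, and 1-tosylethyl isocyanide gives C2, N3, C4 and the methyl group.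
- The aldimine comes from 3-(3,4-dimethoxyphenyl)propanal (by oxidation of the propanol) and 2,4-dimethoxybenzylamine; the isocyanide comes from tosylmethyl isocyanide and iodomethane.

Key step: step 4

Assumption: the 1H and 3H tautomers of the N-unsubstituted imidazoles are one compound in solution, so only one tautomer is drawn and it does not matter which ring nitrogen carried the removable benzyl group.

**Route**

Step 1
Reactants: 1 3-(3,4-dimethoxyphenyl)propan-1-ol
Product: 2 3-(3,4-dimethoxyphenyl)propanal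
Conditions: TEMPO (10 mol%), PhI(OAc)2 (1.1 equiv), CH2Cl2, rt
Reagents that add atoms: none
Why: The TEMPO/PhI(OAc)2 oxoammonium oxidation of a primary alcohol should stop at the aldehyde and leave the electron-rich veratryl ring untouched.

Step 2
Reactants: 2 3-(3,4-dimethoxyphenyl)propanal; 3 2,4-dimethoxybenzylamine
Product: 4 (E)-N-(2,4-dimethoxybenzyl)-3-(3,4-dimethoxyphenyl)propan-1-imine
Conditions: MgSO4, CH2Cl2, 0 °C → rt; filter, concentrate, use crude at once
Reagents that add atoms: none
Why: Imine condensation of a primary amine with an aldehyde over a drying agent should give the E-aldimine, and neutral conditions at low temperature limit aldol and enamine side reactions of the enolisable aldehyde.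

Step 3
Reactants: 5 tosylmethyl isocyanide (TosMIC)
Product: 6 1-tosylethyl isocyanide (racemic)
Conditions: MeI (1.1 equiv), Bu4NI (cat.), 30% aq NaOH, CH2Cl2, 0 °C
Reagents that add atoms: iodomethane, CI
Why: Phase-transfer C-alkylation of the sulfonyl- and isocyanide-activated methylene is the known route to mono-alkylated TosMIC, and the less acidic, more hindered product resists a second methylation when about one equivalent of MeI is used.

Step 4
Reactants: 4 (E)-N-(2,4-dimethoxybenzyl)-3-(3,4-dimethoxyphenyl)propan-1-imine; 6 1-tosylethyl isocyanide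
Product: 8 1-(2,4-dimethoxybenzyl)-5-[2-(3,4-dimethoxyphenyl)ethyl]-4-methylimidazole, via tosylimidazoline 7 (not isolated)
Conditions: K2CO3 (2 equiv), 4 Å molecular sieves, DMF, rt → 45 °C
Reagents that add atoms: none
Why: K2CO3 deprotonates the sulfonyl- and isocyanide-activated C–H of 6, and the carbanion adds to the imine carbon of 4 to form the ring C4–C5 bond. The resulting amide nitrogen then attacks the isocyanide carbon in a 5-endo-dig closure that forms N1–C2 and, after protonation at C2, gives tosylimidazoline 7. Loss of p-toluenesulfinate from C4 together with the C5 proton aromatises 7 to imidazole 8; this is the van Leusen imidazole synthesis in its known form with an α-alkylated tosylmethyl isocyanide and an aldimine. The two stereocentres of 7 are transient and vanish on aromatisation, so no stereocontrol is needed. Regiochemistry is fixed by the mechanism, since the imine carbon can only become C5 next to the benzylated N1 and the methyl-bearing isocyanide carbon can only become C4. The selectivity to be won is addition to C=N ahead of imine–enamine tautomerisation and aza-aldol self-condensation of the enolisable aldimine, which the preformed water-free imine, the mild heterogeneous base and the absence of free aldehyde (no oxazole channel) are meant to secure.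

Step 5
Reactants: 8 1-(2,4-dimethoxybenzyl)-5-[2-(3,4-dimethoxyphenyl)ethyl]-4-methylimidazole; 9 tert-butyl(4-iodobutoxy)dimethylsilane
Product: 11 2-[4-(tert-butyldimethylsilyloxy)butyl]-1-(2,4-dimethoxybenzyl)-5-[2-(3,4-dimethoxyphenyl)ethyl]-4-methylimidazole, via 2-lithioimidazole 10 (not isolated)
Conditions: n-BuLi (1.1 equiv), THF, −78 °C; then 9 (1.3 equiv), DMPU, −78 °C → rt
Reagents that add atoms: none
Why: The C2–H between the two ring nitrogens is the kinetically most acidic site of an N1-benzylated imidazole, so azole C2-lithiation at −78 °C followed by SN2 alkylation with the primary iodide should install the chain while the silyl ether stays intact.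

Step 6
Reactants: 11 2-[4-(tert-butyldimethylsilyloxy)butyl]-1-(2,4-dimethoxybenzyl)-5-[2-(3,4-dimethoxyphenyl)ethyl]-4-methylimidazole
Product: 14 4-{4-[2-(3,4-dimethoxyphenyl)ethyl]-5-methyl-1H-imidazol-2-yl}butan-1-ol (cypholophine), via N-dimethoxybenzyl alcohol 12 (not isolated), via trifluoroacetate ester 13 (not isolated)
Conditions: CF3CO2H, 1,3-dimethoxybenzene (5 equiv), rt then 70 °C; evaporate; K2CO3, MeOH, rt
Reagents that add atoms: none
Why: Acidolysis in TFA cleaves the primary silyl ether at room temperature to give 12, and on heating the N3-protonated imidazolium releases the resonance-stabilised 2,4-dimethoxybenzyl cation (SN1-type N-debenzylation), which 1,3-dimethoxybenzene traps by Friedel–Crafts alkylation before it can attack the less nucleophilic veratryl ring, while the trifluoroacetate ester 13 formed from the free alcohol in hot TFA is cleaved by K2CO3/MeOH transesterification.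

Step 7
Reactants: 14 4-{4-[2-(3,4-dimethoxyphenyl)ethyl]-5-methyl-1H-imidazol-2-yl}butan-1-ol
Product: 15 4-{4-[2-(3,4-dimethoxyphenyl)ethyl]-5-methyl-1H-imidazol-2-yl}butyl acetate (O-acetylcypholophine)
Conditions: Ac2O (1.2 equiv), pyridine, DMAP (cat.), CH2Cl2, 0 °C → rt; MeOH quench, aq NaHCO3 work-up
Reagents that add atoms: acetic anhydride, CC(=O)OC(C)=O
Why: DMAP-catalysed acyl transfer from Ac2O should esterify the unhindered primary alcohol, and any N-acetylimidazole formed alongside is an activated amide that is solvolysed in the methanol/bicarbonate work-up, so only the O-acetate remains.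

**Compound list**

1 | 3-(3,4-dimethoxyphenyl)propan-1-ol | COc1ccc(CCCO)cc1OC | starting material
2 | 3-(3,4-dimethoxyphenyl)propanal | COc1ccc(CCC=O)cc1OC | intermediate
3 | 2,4-dimethoxybenzylamine | COc1ccc(CN)c(OC)c1 | starting material
4 | (E)-N-(2,4-dimethoxybenzyl)-3-(3,4-dimethoxyphenyl)propan-1-imine | COc1ccc(CC/C=N/Cc2ccc(OC)cc2OC)cc1OC | intermediate
5 | tosylmethyl isocyanide (TosMIC) | [C-]#[N+]CS(=O)(=O)c1ccc(C)cc1 | starting material
6 | 1-tosylethyl isocyanide (racemic) | CC([N+]#[C-])S(=O)(=O)c1ccc(C)cc1 | intermediate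
7 | 1-(2,4-dimethoxybenzyl)-5-[2-(3,4-dimethoxyphenyl)ethyl]-4-methyl-4-tosyl-4,5-dihydro-1H-imidazole (racemic, mixture of diastereomers, not isolated) | COc1ccc(CCC2N(Cc3ccc(OC)cc3OC)C=NC2(C)S(=O)(=O)c2ccc(C)cc2)cc1OC | intermediate
8 | 1-(2,4-dimethoxybenzyl)-5-[2-(3,4-dimethoxyphenyl)ethyl]-4-methylimidazole | COc1ccc(CCc2c(C)ncn2Cc2ccc(OC)cc2OC)cc1OC | intermediate
9 | tert-butyl(4-iodobutoxy)dimethylsilane | CC(C)(C)[Si](C)(C)OCCCCI | starting material
10 | 1-(2,4-dimethoxybenzyl)-5-[2-(3,4-dimethoxyphenyl)ethyl]-2-lithio-4-methylimidazole (not isolated) | [Li]c1nc(C)c(CCc2ccc(OC)c(OC)c2)n1Cc1ccc(OC)cc1OC | intermediate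
11 | 2-[4-(tert-butyldimethylsilyloxy)butyl]-1-(2,4-dimethoxybenzyl)-5-[2-(3,4-dimethoxyphenyl)ethyl]-4-methylimidazole | COc1ccc(CCc2c(C)nc(CCCCO[Si](C)(C)C(C)(C)C)n2Cc2ccc(OC)cc2OC)cc1OC | intermediate
12 | 4-{1-(2,4-dimethoxybenzyl)-5-[2-(3,4-dimethoxyphenyl)ethyl]-4-methylimidazol-2-yl}butan-1-ol (not isolated) | COc1ccc(CCc2c(C)nc(CCCCO)n2Cc2ccc(OC)cc2OC)cc1OC | intermediate
13 | 4-{4-[2-(3,4-dimethoxyphenyl)ethyl]-5-methyl-1H-imidazol-2-yl}butyl trifluoroacetate (not isolated) | COc1ccc(CCc2nc(CCCCOC(=O)C(F)(F)F)[nH]c2C)cc1OC | intermediate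
14 | 4-{4-[2-(3,4-dimethoxyphenyl)ethyl]-5-methyl-1H-imidazol-2-yl}butan-1-ol (cypholophine) | COc1ccc(CCc2nc(CCCCO)[nH]c2C)cc1OC | intermediate
15 | 4-{4-[2-(3,4-dimethoxyphenyl)ethyl]-5-methyl-1H-imidazol-2-yl}butyl acetate (O-acetylcypholophine) | COc1ccc(CCc2nc(CCCCOC(C)=O)[nH]c2C)cc1OC | target

**Step count**

Total: 7 steps. Longest linear sequence: 6 steps (steps 1, 2, 4, 5, 6, 7); step 3 is a one-step side branch.

**Steps most likely to fail**

1. Step 4 (key step). The enolisable aldimine may tautomerise to its enamine and self-condense (aza-aldol) faster than the hindered secondary sulfonyl carbanion adds, or it may hydrolyse and divert the isocyanide into oxazole formation. The fallback sets out from aldehyde 2, gives up the isocyanide chemistry for a Radziszewski condensation, and rejoins the route at alcohol 14, by-passing steps 5 and 6. 1-Ethoxyvinyllithium F1 (made in the flask from ethyl vinyl ether and t-BuLi, THF, −78 °C) is added to 2 to give 5-(3,4-dimethoxyphenyl)-2-ethoxypent-1-en-3-ol F2. Dilute aqueous HCl hydrolyses the enol ether to 5-(3,4-dimethoxyphenyl)-3-hydroxypentan-2-one F3, and Dess–Martin periodinane oxidises this to 5-(3,4-dimethoxyphenyl)pentane-2,3-dione F4. Condensation of F4 with commercial tetrahydro-2H-pyran-2-ol (the lactol form of 5-hydroxypentanal) and NH4OAc in AcOH/MeOH at 60 °C should give 14 directly.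

2. Step 5. The 2-lithioimidazole may act as a base rather than a nucleophile (E2 elimination from the primary iodide with proton return to C2), or lithiation may stray to the benzylic N–CH2 position. The fallback sets out from imidazole 8 through its lithio derivative 10 and comes back at 11. Quenching 10 with I2 at −78 °C gives 1-(2,4-dimethoxybenzyl)-5-[2-(3,4-dimethoxyphenyl)ethyl]-2-iodo-4-methylimidazole F5. Sonogashira coupling of F5 with commercial tert-butyl(but-3-yn-1-yloxy)dimethylsilane (PdCl2(PPh3)2, CuI, Et3N, DMF, 60 °C) gives 2-[4-(tert-butyldimethylsilyloxy)but-1-yn-1-yl]-1-(2,4-dimethoxybenzyl)-5-[2-(3,4-dimethoxyphenyl)ethyl]-4-methylimidazole F6. Hydrogenation (H2, Pd/C, EtOAc) saturates the triple bond and should give 11.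

3. Step 6. Heterolysis of the N–CH2Ar bond may be incomplete, or the dimethoxybenzyl cation may alkylate the veratryl ring of the substrate in competition with the scavenger. The fallback sets out from aldehyde 2, replaces the acid-labile group by a benzyl group that is removed reductively without a benzylic cation, and comes back at alcohol 14. Condensation of 2 with benzylamine (MgSO4, CH2Cl2) gives (E)-N-benzyl-3-(3,4-dimethoxyphenyl)propan-1-imine F7. Van Leusen reaction with 6 (K2CO3, DMF) passes through 1-benzyl-5-[2-(3,4-dimethoxyphenyl)ethyl]-4-methyl-4-tosyl-4,5-dihydro-1H-imidazole F8 to 1-benzyl-5-[2-(3,4-dimethoxyphenyl)ethyl]-4-methylimidazole F9. n-BuLi (THF, −78 °C) forms 1-benzyl-5-[2-(3,4-dimethoxyphenyl)ethyl]-2-lithio-4-methylimidazole F10, which is alkylated by iodide 9 to 1-benzyl-2-[4-(tert-butyldimethylsilyloxy)butyl]-5-[2-(3,4-dimethoxyphenyl)ethyl]-4-methylimidazole F11. Treatment with H2 over Pd(OH)2/C in methanolic HCl at 50 °C first frees 4-{1-benzyl-5-[2-(3,4-dimethoxyphenyl)ethyl]-4-methylimidazol-2-yl}butan-1-ol F12 by methanolysis of the silyl ether, and hydrogenolysis of the N-benzyl group then gives 14 after neutralisation.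

**Further compounds**

F1 | step 4 | 1-ethoxyvinyllithium | [Li]C(=C)OCC
F2 | step 4 | 5-(3,4-dimethoxyphenyl)-2-ethoxypent-1-en-3-ol (racemic) | C=C(OCC)C(O)CCc1ccc(OC)c(OC)c1
F3 | step 4 | 5-(3,4-dimethoxyphenyl)-3-hydroxypentan-2-one (racemic) | CC(=O)C(O)CCc1ccc(OC)c(OC)c1
F4 | step 4 | 5-(3,4-dimethoxyphenyl)pentane-2,3-dione | CC(=O)C(=O)CCc1ccc(OC)c(OC)c1
F5 | step 5 | 1-(2,4-dimethoxybenzyl)-5-[2-(3,4-dimethoxyphenyl)ethyl]-2-iodo-4-methylimidazole | COc1ccc(CCc2c(C)nc(I)n2Cc2ccc(OC)cc2OC)cc1OC
F6 | step 5 | 2-[4-(tert-butyldimethylsilyloxy)but-1-yn-1-yl]-1-(2,4-dimethoxybenzyl)-5-[2-(3,4-dimethoxyphenyl)ethyl]-4-methylimidazole | COc1ccc(CCc2c(C)nc(C#CCCO[Si](C)(C)C(C)(C)C)n2Cc2ccc(OC)cc2OC)cc1OC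
F7 | step 6 | (E)-N-benzyl-3-(3,4-dimethoxyphenyl)propan-1-imine | COc1ccc(CC/C=N/Cc2ccccc2)cc1OC
F8 | step 6 | 1-benzyl-5-[2-(3,4-dimethoxyphenyl)ethyl]-4-methyl-4-tosyl-4,5-dihydro-1H-imidazole (racemic, mixture of diastereomers) | COc1ccc(CCC2N(Cc3ccccc3)C=NC2(C)S(=O)(=O)c2ccc(C)cc2)cc1OC
F9 | step 6 | 1-benzyl-5-[2-(3,4-dimethoxyphenyl)ethyl]-4-methylimidazole | COc1ccc(CCc2c(C)ncn2Cc2ccccc2)cc1OC
F10 | step 6 | 1-benzyl-5-[2-(3,4-dimethoxyphenyl)ethyl]-2-lithio-4-methylimidazole | [Li]c1nc(C)c(CCc2ccc(OC)c(OC)c2)n1Cc1ccccc1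
F11 | step 6 | 1-benzyl-2-[4-(tert-butyldimethylsilyloxy)butyl]-5-[2-(3,4-dimethoxyphenyl)ethyl]-4-methylimidazole | COc1ccc(CCc2c(C)nc(CCCCO[Si](C)(C)C(C)(C)C)n2Cc2ccccc2)cc1OC
F12 | step 6 | 4-{1-benzyl-5-[2-(3,4-dimethoxyphenyl)ethyl]-4-methylimidazol-2-yl}butan-1-ol | COc1ccc(CCc2c(C)nc(CCCCO)n2Cc2ccccc2)cc1OC
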